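## Retrosynthetic overview

1. The last bonds made are the ester between the central isocitrate carboxyl of unit A and the 4α‑CH2OH (C15) of unit B, and the two allyl esters that mask the CH2CO2H arms are removed at the very end.
2. Unit A rests on its gem‑dimethyl trans‑decalin (rings A and B holding C5, C9, C10 and the C8=C12 methylene beside the hindered C11–O ether). Both rings are closed in one proton‑initiated cationic bicyclization of an open (2Z,6E)‑3‑(silylmethyl)farnesyl isocitrate ether, ring A (C4–C5) first and ring B (C9–C10) second, under a chiral Lewis‑acid‑assisted Brønsted acid.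
3. Unit B is closed in the same ring order from a Sharpless epoxide at C3–C4 that also brings the C15 oxygen; the C3 hydroxyl is then removed.
4. Both C11–O ethers are made on the open chain by silver oxide alkylation of Frater–Seebach isocitrate triesters [(R)‑malate] with a (Z)‑3‑triflyloxy allylic bromide; the C–Si bond follows by iron‑catalysed coupling.
5. The C15 chain comes from geranyl bromide and the dianion of ethyl acetoacetate.

Key step: step 11

Remarks and assumptions on the chemistry:
- Positions are numbered as in drimanes: C1–C10 for the decalin, C11 for the CH2O on C9, C12 for the methylene on C8, and C15 for the oxygenated 4α‑CH2 of unit B.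
- The (R)‑configured binaphthol acid is assumed to give the 5S,9S,10S series, as it does with other polyprenoids; if the opposite sense is found, the (S)‑ligand is used.
- The ligand of step 11 is a known reagent, made from (R)‑BINOL by mono‑O‑benzylation; its preparation is not counted as a route step.
- Compared with a plain O‑alkylation by a silylated bromide, two details are changed. The isocitrate hydroxyl is alkylated without base, because its alkoxide would lactonise, undergo retro‑aldol cleavage or eliminate. Silicon is introduced only after the ether exists, so that silver‑assisted ionisation cannot end in loss of silicon.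

## Route

**Step 1**
Reactants: 1 geranyl bromide; 2 ethyl acetoacetate
Product: 4 ethyl (6E)-7,11-dimethyl-3-oxododeca-6,10-dienoate, via ethyl acetoacetate dianion 3 (not isolated)
Conditions: NaH, THF, 0 °C; n‑BuLi, 0 °C; then 1, 0 °C → rt; aq. NH4Cl
Reagents that add atoms: none
Why: Acetoacetate dianion γ‑alkylation: the more basic terminal carbanion displaces the primary allylic bromide by SN2, the 6E alkene is untouched and no stereocentre is formed.

**Step 2**
Reactants: 4 ethyl (6E)-7,11-dimethyl-3-oxododeca-6,10-dienoate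
Product: 5 ethyl (2Z,6E)-7,11-dimethyl-3-(trifluoromethylsulfonyloxy)dodeca-2,6,10-trienoate
Conditions: Tf2O, sat. aq. LiOH, toluene, 5 °C
Reagents that add atoms: trifluoromethanesulfonic anhydride, O=S(=O)(OS(=O)(=O)C(F)(F)F)C(F)(F)F
Why: O‑Sulfonylation of the lithium‑chelated enolate should fix the Z geometry (TfO cis to the ester), which later places the silylmethyl group cis to C11.

**Step 3**
Reactants: 6 (R)-malic acid
Product: 9 (R)-3-hydroxy-4-methoxy-4-oxobutanoic acid, via trifluoroacetylmalic anhydride 7 (not isolated), via O-trifluoroacetyl monoester 8 (not isolated)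
Conditions: TFAA, 0 °C → rt, evaporate; MeOH, 0 °C → rt
Reagents that add atoms: methanol, CO
Why: Cyclic anhydride formation and regioselective methanolysis at the carbonyl next to the acyloxy‑bearing carbon, then methanolysis of the trifluoroacetate, should give the 1‑methyl ester without touching the stereocentre.

**Step 4**
Reactants: 9 (R)-3-hydroxy-4-methoxy-4-oxobutanoic acid
Product: 10 1-methyl 4-[2-(trimethylsilyl)ethyl] (R)-2-hydroxybutanedioate
Conditions: Me3SiCH2CH2OH (3 equiv), EDC·HCl, DMAP (cat.), CH2Cl2, 0 °C → rt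
Reagents that add atoms: 2-(trimethylsilyl)ethanol, C[Si](C)(C)CCO
Why: Steglich esterification of the only free carboxyl; the hindered secondary hydroxyl competes poorly with the excess primary alcohol.

**Step 5**
Reactants: 10 1-methyl 4-[2-(trimethylsilyl)ethyl] (R)-2-hydroxybutanedioate; 11 allyl bromoacetate
Product: 13 3-allyl 1-methyl 2-[2-(trimethylsilyl)ethyl] (1R,2S)-1-hydroxypropane-1,2,3-tricarboxylate, via malate dianion 12 (not isolated)
Conditions: LiHMDS (2.2 equiv), THF, −78 → −20 °C; 11, −78 °C; AcOH quench at −78 °C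
Reagents that add atoms: none
Why: Frater–Seebach alkylation: the chelated dilithio alkoxide–enolate is alkylated anti to the alkoxide, which should set the new centre as S (natural threo isocitrate), and the cold quench avoids γ‑lactonisation onto the new ester.

**Step 6**
Reactants: 14 dimethyl (R)-malate; 11 allyl bromoacetate
Product: 16 3-allyl 1,2-dimethyl (1R,2S)-1-hydroxypropane-1,2,3-tricarboxylate, via dimethyl malate dianion 15 (not isolated)
Conditions: LiHMDS (2.2 equiv), THF, −78 → −20 °C; 11, −78 °C; AcOH quench at −78 °C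
Reagents that add atoms: none
Why: Frater–Seebach alkylation as in step 5, anti to the alkoxide, setting the central centre as S.

**Step 7**
Reactants: 5 ethyl (2Z,6E)-7,11-dimethyl-3-(trifluoromethylsulfonyloxy)dodeca-2,6,10-trienoate
Product: 17 (2Z,6E)-1-hydroxy-7,11-dimethyldodeca-2,6,10-trien-3-yl trifluoromethanesulfonate
Conditions: DIBAL‑H (2.3 equiv), CH2Cl2, −78 °C; Rochelle salt
Reagents that add atoms: none
Why: DIBAL‑H 1,2‑reduction of the enoate to the allylic alcohol at low temperature, with the alkenyl triflate and the alkene geometry retained.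

**Step 8**
Reactants: 17 (2Z,6E)-1-hydroxy-7,11-dimethyldodeca-2,6,10-trien-3-yl trifluoromethanesulfonate
Product: 18 (2Z,6E)-1-bromo-7,11-dimethyldodeca-2,6,10-trien-3-yl trifluoromethanesulfonate
Conditions: CBr4, PPh3, CH2Cl2, 0 °C
Reagents that add atoms: carbon tetrabromide, BrC(Br)(Br)Br
Why: Appel bromination by SN2 at the primary allylic carbon under neutral conditions.

**Step 9**
Reactants: 18 (2Z,6E)-1-bromo-7,11-dimethyldodeca-2,6,10-trien-3-yl trifluoromethanesulfonate; 13 3-allyl 1-methyl 2-[2-(trimethylsilyl)ethyl] (1R,2S)-1-hydroxypropane-1,2,3-tricarboxylate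
Product: 19 3-allyl 1-methyl 2-[2-(trimethylsilyl)ethyl] (1R,2S)-1-{[(2Z,6E)-7,11-dimethyl-3-(trifluoromethylsulfonyloxy)dodeca-2,6,10-trien-1-yl]oxy}propane-1,2,3-tricarboxylate
Conditions: 13 (1.5 equiv), Ag2O (2 equiv), 4 Å MS, CH2Cl2, rt, dark
Reagents that add atoms: none
Why: Silver(I) oxide‑promoted Williamson‑type O‑alkylation without base, so no free alkoxide can lactonise, undergo retro‑aldol cleavage or eliminate; the electron‑poor triflyloxy allyl bromide reacts at the primary carbon and both isocitrate centres are untouched.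

**Step 10**
Reactants: 19 the triflate ether of step 9; 20 (trimethylsilyl)methylmagnesium chloride
Product: 21 3-allyl 1-methyl 2-[2-(trimethylsilyl)ethyl] (1R,2S)-1-{[(2Z,6E)-7,11-dimethyl-3-[(trimethylsilyl)methyl]dodeca-2,6,10-trien-1-yl]oxy}propane-1,2,3-tricarboxylate
Conditions: 20 (1.5 equiv), Fe(acac)3 (5 mol %), THF/NMP, −30 °C
Reagents that add atoms: none
Why: Iron‑catalysed Kumada‑type coupling of the alkenyl triflate with retention of alkene geometry; the fast low‑temperature coupling should spare the esters, and Pd(0) or Ni(0), which would ionise the allyl ester, are avoided.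

**Step 11** (key step)
Reactants: 21 the allylsilane farnesyl isocitrate ether of step 10
Product: 22 3-allyl 1-methyl 2-[2-(trimethylsilyl)ethyl] (1R,2S)-1-{[(5S,9S,10S)-drim-8(12)-en-11-yl]oxy}propane-1,2,3-tricarboxylate
Conditions: (R)-2-(2-fluorobenzyloxy)-2'-hydroxy-1,1'-binaphthyl (2.2 equiv), SnCl4 (2.0 equiv), toluene, −78 °C, 48 h; aq. NaHCO3
Reagents that add atoms: none
Why: This is a Lewis‑acid‑assisted chiral Brønsted acid polyene cyclization with allylsilane termination (closest known types: the enantioselective protonative cyclization of polyprenoids and the allylsilane‑terminated bicyclization of silylated farnesyl esters), in which the tin‑bound chiral phenol protonates C3 of the terminal alkene on one enantioface while C5=C10 and then the C8=C9 allylsilane add through a chair–chair fold. Ring A closes by a 6‑endo‑trig cation–olefin addition (C4–C5) and ring B by a second 6‑endo‑trig addition (C9–C10), the β‑silyl cation at C8 collapsing to the C8=C12 methylene. C5 and C10 arise trans by anti addition across the 6E alkene, C9 follows from the allylsilane geometry (chain trans to C11, so C11 becomes equatorial and β), and the absolute sense is set by the chiral acid because the isocitrate centres are remote. The step needs protonation at the terminal trisubstituted alkene and not at the allylsilane or the allyl ester, which the substrate secures because C9 is deactivated and shielded by the allylic ether and the allyl ester alkene is monosubstituted and electron‑poor. It also needs the allylic C11–O bond to survive tin coordination, which the low temperature and the poor leaving‑group ability of the alkoxy ester should secure. Since the isocitrate is enantiopure, product from the wrong enantioface is a diastereomer and should be removable by chromatography.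

**Step 12**
Reactants: 22 the protected unit A monomer of step 11
Product: 23 (2S,3R)-2-[2-(allyloxy)-2-oxoethyl]-3-{[(5S,9S,10S)-drim-8(12)-en-11-yl]oxy}-4-methoxy-4-oxobutanoic acid
Conditions: TBAF (1.5 equiv), THF, 0 °C; aq. KHSO4
Reagents that add atoms: none
Why: Fluoride‑induced β‑fragmentation of the 2‑(trimethylsilyl)ethyl ester; methyl and allyl esters and the exocyclic alkene should be inert to fluoride at 0 °C.

**Step 13**
Reactants: 5 ethyl (2Z,6E)-7,11-dimethyl-3-(trifluoromethylsulfonyloxy)dodeca-2,6,10-trienoate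
Product: 24 ethyl (2Z,6E,10E)-12-hydroxy-7,11-dimethyl-3-(trifluoromethylsulfonyloxy)dodeca-2,6,10-trienoate
Conditions: SeO2 (0.3 equiv), t‑BuOOH (3 equiv), salicylic acid (cat.), CH2Cl2, rt
Reagents that add atoms: tert-butyl hydroperoxide, CC(C)(C)OO; selenium dioxide, O=[Se]=O
Why: Selenium dioxide allylic oxidation (ene reaction, then [2,3] shift) with its usual preference for the E‑methyl of the terminal isopropylidene; the enol triflate alkene is too electron‑poor to react.

**Step 14**
Reactants: 24 the ω‑allylic alcohol of step 13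
Product: 25 ethyl (2Z,6E)-9-[(2S,3S)-3-(hydroxymethyl)-3-methyloxiran-2-yl]-7-methyl-3-(trifluoromethylsulfonyloxy)nona-2,6-dienoate
Conditions: Ti(OiPr)4 (10 mol %), L‑(+)‑DET (12 mol %), t‑BuOOH, 4 Å MS, CH2Cl2, −20 °C
Reagents that add atoms: tert-butyl hydroperoxide, CC(C)(C)OO
Why: Sharpless asymmetric epoxidation: only the allylic‑alcohol alkene reacts, and the L‑(+)‑tartrate catalyst should deliver oxygen to the face that gives the (2S,3S)‑epoxy alcohol.

**Step 15**
Reactants: 25 the epoxy alcohol of step 14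
Product: 26 ethyl (2Z,6E)-9-[(2S,3S)-3-(tert-butyldiphenylsilyloxymethyl)-3-methyloxiran-2-yl]-7-methyl-3-(trifluoromethylsulfonyloxy)nona-2,6-dienoate
Conditions: TBDPSCl, imidazole, DMF, 0 °C → rt
Reagents that add atoms: tert-butyl(chloro)diphenylsilane, CC(C)(C)[Si](Cl)(c1ccccc1)c1ccccc1
Why: Silylation of the primary hydroxyl gives an ether that should survive hydride, silver, Grignard and Lewis acid reagents.

**Step 16**
Reactants: 26 the silyl ether of step 15
Product: 27 (2Z,6E)-9-[(2S,3S)-3-(tert-butyldiphenylsilyloxymethyl)-3-methyloxiran-2-yl]-1-hydroxy-7-methylnona-2,6-dien-3-yl trifluoromethanesulfonate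
Conditions: DIBAL‑H (2.3 equiv), CH2Cl2, −78 °C; Rochelle salt
Reagents that add atoms: none
Why: DIBAL‑H 1,2‑reduction of the enoate; the trisubstituted epoxide, the silyl ether and the alkenyl triflate should not react at −78 °C.

**Step 17**
Reactants: 27 the allylic alcohol of step 16
Product: 28 (2Z,6E)-1-bromo-9-[(2S,3S)-3-(tert-butyldiphenylsilyloxymethyl)-3-methyloxiran-2-yl]-7-methylnona-2,6-dien-3-yl trifluoromethanesulfonate
Conditions: CBr4, PPh3, 2,6‑lutidine, CH2Cl2, −20 → 0 °C
Reagents that add atoms: carbon tetrabromide, BrC(Br)(Br)Br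
Why: Buffered Appel bromination by SN2 at the primary allylic carbon, the base protecting the epoxide from acid.

**Step 18**
Reactants: 28 the epoxy bromide of step 17; 16 3-allyl 1,2-dimethyl (1R,2S)-1-hydroxypropane-1,2,3-tricarboxylate
Product: 29 3-allyl 1,2-dimethyl (1R,2S)-1-{[(2Z,6E)-9-[(2S,3S)-3-(tert-butyldiphenylsilyloxymethyl)-3-methyloxiran-2-yl]-7-methyl-3-(trifluoromethylsulfonyloxy)nona-2,6-dien-1-yl]oxy}propane-1,2,3-tricarboxylate
Conditions: 16 (1.5 equiv), Ag2O (2 equiv), 4 Å MS, CH2Cl2, rt, dark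
Reagents that add atoms: none
Why: Silver(I) oxide‑promoted O‑alkylation as in step 9; the ether from the minor epoxide enantiomer is now a diastereomer and can be removed.

**Step 19**
Reactants: 29 the epoxy triflate ether of step 18; 20 (trimethylsilyl)methylmagnesium chloride
Product: 30 3-allyl 1,2-dimethyl (1R,2S)-1-{[(2Z,6E)-9-[(2S,3S)-3-(tert-butyldiphenylsilyloxymethyl)-3-methyloxiran-2-yl]-7-methyl-3-[(trimethylsilyl)methyl]nona-2,6-dien-1-yl]oxy}propane-1,2,3-tricarboxylate
Conditions: 20 (1.5 equiv), Fe(acac)3 (5 mol %), THF/NMP, −30 °C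
Reagents that add atoms: none
Why: Iron‑catalysed Kumada‑type coupling as in step 10, with retention of geometry; the trisubstituted epoxide should be inert at −30 °C.

**Step 20**
Reactants: 30 the epoxy allylsilane of step 19
Product: 31 3-allyl 1,2-dimethyl (1R,2S)-1-{[(3S,4R,5R,9S,10S)-15-(tert-butyldiphenylsilyloxy)-3-hydroxydrim-8(12)-en-11-yl]oxy}propane-1,2,3-tricarboxylate
Conditions: MeAlCl2 (3 equiv), CH2Cl2, −78 °C; aq. Rochelle salt, then dilute citric acid
Reagents that add atoms: none
Why: Lewis‑acid‑promoted epoxide‑initiated cation–olefin bicyclization with allylsilane termination: anti opening at the tertiary C4 through a chair–chair fold should give 3β‑OH and the equatorial 4α‑CH2OSi (from the E substituent), the trans ring fusion and β‑C11, with the absolute configuration taken from the epoxide and C8=C12 fixed by loss of silicon.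

**Step 21**
Reactants: 31 the 3β‑hydroxy bicycle of step 20
Product: 32 3-allyl 1,2-dimethyl (1R,2S)-1-{[(3S,4R,5R,9S,10S)-15-(tert-butyldiphenylsilyloxy)-3-(imidazol-1-ylthiocarbonyloxy)drim-8(12)-en-11-yl]oxy}propane-1,2,3-tricarboxylate
Conditions: 1,1'-thiocarbonyldiimidazole (3 equiv), DMAP, ClCH2CH2Cl, 70 °C
Reagents that add atoms: 1,1'-thiocarbonyldiimidazole, S=C(n1ccnc1)n1ccnc1
Why: Thioacylation of the only free hydroxyl prepares the Barton–McCombie deoxygenation under neutral conditions that spare the esters.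

**Step 22**
Reactants: 32 the thiocarbonylimidazolide of step 21
Product: 33 3-allyl 1,2-dimethyl (1R,2S)-1-{[(4R,5R,9S,10S)-15-(tert-butyldiphenylsilyloxy)drim-8(12)-en-11-yl]oxy}propane-1,2,3-tricarboxylate
Conditions: Bu3SnH, AIBN (cat.), toluene, 100 °C
Reagents that add atoms: none
Why: Barton–McCombie radical deoxygenation: the secondary C3 radical cannot reach the exocyclic alkene in the rigid trans‑decalin and is reduced by the stannane, removing the auxiliary C3 oxygen.

**Step 23**
Reactants: 33 the silyl ether of step 22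
Product: 34 3-allyl 1,2-dimethyl (1R,2S)-1-{[(4R,5R,9S,10S)-15-hydroxydrim-8(12)-en-11-yl]oxy}propane-1,2,3-tricarboxylate
Conditions: TBAF, AcOH (1:1), THF, rt → 40 °C
Reagents that add atoms: none
Why: Buffered fluoride desilylation frees the neopentyl primary alcohol while the acetic acid buffer keeps the β‑alkoxy esters from eliminating.

**Step 24**
Reactants: 23 the unit A acid of step 12; 34 the unit B alcohol of step 23
Product: 36 bis(allyl) ester of the target (unit A central carboxyl esterified with C15–OH of unit B), via mixed anhydride 35 (not isolated)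
Conditions: 2,4,6‑trichlorobenzoyl chloride, i‑Pr2NEt, THF, 0 °C; then 34, DMAP, toluene, rt
Reagents that add atoms: none
Why: Yamaguchi esterification: the acylpyridinium from the mixed anhydride should acylate the hindered neopentyl alcohol, and the cold, weakly basic activation limits epimerisation or β‑elimination at the activated acid.

**Step 25**
Reactants: 36 the bis(allyl) ester of step 24
Product: 37 CNP0139922.2 (target)
Conditions: Pd(PPh3)4 (5 mol %), morpholine, THF, rt; pH 3–4 work‑up
Reagents that add atoms: none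
Why: Palladium(0)‑catalysed allyl transfer to morpholine (Tsuji–Trost deallylation) is neutral and should free both arm acids without touching the methyl esters, the neopentyl ester or the exocyclic alkenes.

## Compound list

1 | geranyl bromide | CC(C)=CCC/C(C)=C/CBr | starting material
2 | ethyl acetoacetate | CCOC(=O)CC(C)=O | starting material
3 | ethyl acetoacetate dianion (sodium lithium salt) | [Na+].[Li+].[CH2-]C(=O)[CH-]C(=O)OCC | intermediate
4 | ethyl (6E)-7,11-dimethyl-3-oxododeca-6,10-dienoate | CC(C)=CCC/C(C)=C/CCC(=O)CC(=O)OCC | intermediate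
5 | ethyl (2Z,6E)-7,11-dimethyl-3-(trifluoromethylsulfonyloxy)dodeca-2,6,10-trienoate | CC(C)=CCC/C(C)=C/CC/C(OS(=O)(=O)C(F)(F)F)=C/C(=O)OCC | intermediate
6 | (R)-malic acid | O[C@@H](C(=O)O)CC(=O)O | starting material
7 | (R)-2,5-dioxooxolan-3-yl trifluoroacetate (trifluoroacetylmalic anhydride) | O=C1C[C@@H](OC(=O)C(F)(F)F)C(=O)O1 | intermediate
8 | (R)-4-methoxy-4-oxo-3-(trifluoroacetoxy)butanoic acid | OC(=O)C[C@@H](OC(=O)C(F)(F)F)C(=O)OC | intermediate
9 | (R)-3-hydroxy-4-methoxy-4-oxobutanoic acid | O[C@@H](C(=O)OC)CC(=O)O | intermediate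
10 | 1-methyl 4-[2-(trimethylsilyl)ethyl] (R)-2-hydroxybutanedioate | O[C@@H](C(=O)OC)CC(=O)OCC[Si](C)(C)C | intermediate
11 | allyl bromoacetate | C=CCOC(=O)CBr | starting material
12 | dilithio alkoxide–enolate of 10 | [Li+].[Li+].[O-][C@@H](C(=O)OC)C=C([O-])OCC[Si](C)(C)C | intermediate
13 | 3-allyl 1-methyl 2-[2-(trimethylsilyl)ethyl] (1R,2S)-1-hydroxypropane-1,2,3-tricarboxylate | O[C@@H](C(=O)OC)[C@H](CC(=O)OCC=C)C(=O)OCC[Si](C)(C)C | intermediate
14 | dimethyl (R)-malate | O[C@@H](C(=O)OC)CC(=O)OC | starting material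
15 | dilithio alkoxide–enolate of 14 | [Li+].[Li+].[O-][C@@H](C(=O)OC)C=C([O-])OC | intermediate
16 | 3-allyl 1,2-dimethyl (1R,2S)-1-hydroxypropane-1,2,3-tricarboxylate | O[C@@H](C(=O)OC)[C@H](CC(=O)OCC=C)C(=O)OC | intermediate
17 | (2Z,6E)-1-hydroxy-7,11-dimethyldodeca-2,6,10-trien-3-yl trifluoromethanesulfonate | CC(C)=CCC/C(C)=C/CC/C(OS(=O)(=O)C(F)(F)F)=C/CO | intermediate
18 | (2Z,6E)-1-bromo-7,11-dimethyldodeca-2,6,10-trien-3-yl trifluoromethanesulfonate | CC(C)=CCC/C(C)=C/CC/C(OS(=O)(=O)C(F)(F)F)=C/CBr | intermediate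
19 | triflate ether of 13 with the (2Z,6E)-C15 chain | CC(C)=CCC/C(C)=C/CC/C(OS(=O)(=O)C(F)(F)F)=C/CO[C@@H](C(=O)OC)[C@H](CC(=O)OCC=C)C(=O)OCC[Si](C)(C)C | intermediate
20 | (trimethylsilyl)methylmagnesium chloride | C[Si](C)(C)C[Mg]Cl | starting material
21 | allylsilane farnesyl isocitrate ether (key‑step precursor) | CC(C)=CCC/C(C)=C/CC/C(C[Si](C)(C)C)=C/CO[C@@H](C(=O)OC)[C@H](CC(=O)OCC=C)C(=O)OCC[Si](C)(C)C | intermediate
22 | protected unit A monomer, (5S,9S,10S)-drim-8(12)-en-11-yl isocitrate ether | C=C1CC[C@H]2C(C)(C)CCC[C@]2(C)[C@H]1CO[C@@H](C(=O)OC)[C@H](CC(=O)OCC=C)C(=O)OCC[Si](C)(C)C | intermediate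
23 | unit A central acid | C=C1CC[C@H]2C(C)(C)CCC[C@]2(C)[C@H]1CO[C@@H](C(=O)OC)[C@H](CC(=O)OCC=C)C(=O)O | intermediate
24 | ethyl (2Z,6E,10E)-12-hydroxy-7,11-dimethyl-3-(trifluoromethylsulfonyloxy)dodeca-2,6,10-trienoate | OC/C(C)=C/CC/C(C)=C/CC/C(OS(=O)(=O)C(F)(F)F)=C/C(=O)OCC | intermediate
25 | ethyl (2Z,6E)-9-[(2S,3S)-3-(hydroxymethyl)-3-methyloxiran-2-yl]-7-methyl-3-(trifluoromethylsulfonyloxy)nona-2,6-dienoate | OC[C@]1(C)O[C@H]1CC/C(C)=C/CC/C(OS(=O)(=O)C(F)(F)F)=C/C(=O)OCC | intermediate
26 | tert-butyldiphenylsilyl ether of 25 | CC(C)(C)[Si](OC[C@]1(C)O[C@H]1CC/C(C)=C/CC/C(OS(=O)(=O)C(F)(F)F)=C/C(=O)OCC)(c2ccccc2)c2ccccc2 | intermediate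
27 | epoxy silyl ether allylic alcohol | CC(C)(C)[Si](OC[C@]1(C)O[C@H]1CC/C(C)=C/CC/C(OS(=O)(=O)C(F)(F)F)=C/CO)(c2ccccc2)c2ccccc2 | intermediate
28 | epoxy silyl ether allylic bromide | CC(C)(C)[Si](OC[C@]1(C)O[C@H]1CC/C(C)=C/CC/C(OS(=O)(=O)C(F)(F)F)=C/CBr)(c2ccccc2)c2ccccc2 | intermediate
29 | epoxy triflate ether of 16 | CC(C)(C)[Si](OC[C@]1(C)O[C@H]1CC/C(C)=C/CC/C(OS(=O)(=O)C(F)(F)F)=C/CO[C@@H](C(=O)OC)[C@H](CC(=O)OCC=C)C(=O)OC)(c2ccccc2)c2ccccc2 | intermediate
30 | epoxy allylsilane ether of 16 | CC(C)(C)[Si](OC[C@]1(C)O[C@H]1CC/C(C)=C/CC/C(C[Si](C)(C)C)=C/CO[C@@H](C(=O)OC)[C@H](CC(=O)OCC=C)C(=O)OC)(c2ccccc2)c2ccccc2 | intermediate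
31 | (3S,4R,5R,9S,10S)-15-(tert-butyldiphenylsilyloxy)-3-hydroxydrim-8(12)-en-11-yl ether of 16 | CC(C)(C)[Si](OC[C@]1(C)[C@@H](O)CC[C@]2(C)[C@@H](CO[C@@H](C(=O)OC)[C@H](CC(=O)OCC=C)C(=O)OC)C(=C)CC[C@@H]12)(c3ccccc3)c3ccccc3 | intermediate
32 | 3-O-(imidazol-1-ylthiocarbonyl) derivative of 31 | CC(C)(C)[Si](OC[C@]1(C)[C@@H](OC(=S)n4ccnc4)CC[C@]2(C)[C@@H](CO[C@@H](C(=O)OC)[C@H](CC(=O)OCC=C)C(=O)OC)C(=C)CC[C@@H]12)(c3ccccc3)c3ccccc3 | intermediate
33 | (4R,5R,9S,10S)-15-(tert-butyldiphenylsilyloxy)drim-8(12)-en-11-yl ether of 16 | CC(C)(C)[Si](OC[C@]1(C)CCC[C@]2(C)[C@@H](CO[C@@H](C(=O)OC)[C@H](CC(=O)OCC=C)C(=O)OC)C(=C)CC[C@@H]12)(c3ccccc3)c3ccccc3 | intermediate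
34 | unit B alcohol, (4R,5R,9S,10S)-15-hydroxydrim-8(12)-en-11-yl ether of 16 | OC[C@]1(C)CCC[C@]2(C)[C@@H](CO[C@@H](C(=O)OC)[C@H](CC(=O)OCC=C)C(=O)OC)C(=C)CC[C@@H]12 | intermediate
35 | mixed 2,4,6-trichlorobenzoic anhydride of 23 | C=C1CC[C@H]2C(C)(C)CCC[C@]2(C)[C@H]1CO[C@@H](C(=O)OC)[C@H](CC(=O)OCC=C)C(=O)OC(=O)c3c(Cl)cc(Cl)cc3Cl | intermediate
36 | bis(allyl) ester of the target | C=C1CC[C@H]2C(C)(C)CCC[C@]2(C)[C@H]1CO[C@@H](C(=O)OC)[C@H](CC(=O)OCC=C)C(=O)OC[C@]1(C)CCC[C@]2(C)[C@@H](CO[C@@H](C(=O)OC)[C@H](CC(=O)OCC=C)C(=O)OC)C(=C)CC[C@@H]12 | intermediate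
37 | CNP0139922.2 | C=C1CC[C@H]2C(C)(C)CCC[C@]2(C)[C@H]1CO[C@@H](C(=O)OC)[C@H](CC(=O)O)C(=O)OC[C@]1(C)CCC[C@]2(C)[C@@H](CO[C@@H](C(=O)OC)[C@H](CC(=O)O)C(=O)OC)C(=C)CC[C@@H]12 | target

## Step count and risks

Total step count: 25. Longest linear sequence: 15 steps (steps 1, 2, 13–23, 24, 25).

**Step 11 (key step).** The chiral acid may discriminate the enantiofaces poorly at the initiating protonation because the three esters and the ether oxygen compete for tin. The allylsilane may be protodesilylated, or the allylic ether may be lost together with silicon before the rings close. The fallback takes the absolute configuration from a Sharpless epoxide and sets out from bromide 28 and hydroxy triester 13. Silver oxide alkylation gives the epoxy triflate ether F1, and iron‑catalysed coupling with 20 gives the epoxy allylsilane F2. Cyclization with MeAlCl2 as in step 20 gives the 3β‑hydroxy‑15‑silyloxy bicycle F3. HF·pyridine, which leaves the silylethyl ester intact, gives the 3β,15‑diol F4, and thiocarbonyldiimidazole gives the bis(thiocarbonylimidazolide) F5. A double Barton–McCombie reduction with Bu3SnH in refluxing xylene removes both oxygens, turning C15H2O into the second C4 methyl, and the route is rejoined at 22.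

**Step 20.** The epoxide may open by hydride shift to a ketone, be captured by a neighbouring oxygen, or give only monocyclic material, because C4 carries an inductively withdrawing CH2O group and the Lewis acid is partly bound by the esters. The fallback closes the rings in the radical mode and sets out from hydroxy triester 16. Silver oxide alkylation with commercial (2E,6E)-farnesyl bromide F6 gives the farnesyl ether F7. Selenium dioxide oxidation gives the 12‑hydroxy ether F8, Sharpless epoxidation with L‑(+)‑DET gives the epoxy alcohol F9, and silylation gives the silyl ether F10. Titanocene(III)‑mediated radical epoxypolyene cyclization (Cp2TiCl2 cat., Mn, Me3SiCl, collidine, THF), which ends in the exocyclic alkene without silicon, should then rejoin the route at 31 after mild acidic work‑up. In this mode C4 is set by the preference of the larger CH2OSi group for the equatorial position.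

**Step 9 (the same applies to step 18).** The hindered, electron‑poor secondary hydroxyl may be alkylated too slowly, so that γ‑lactonisation onto the allyl ester or silver‑induced ionisation of the bromide takes over. The fallback replaces the halide/silver pair by an acid‑catalysed imidate alkylation and sets out from alcohol 17. Cl3CCN with catalytic DBU gives the allylic trichloroacetimidate F11, which with 13 and catalytic TMSOTf in CH2Cl2/cyclohexane at −20 °C should give 19, where the route is rejoined.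

## Further compounds

F1 | step 11 | epoxy triflate ether from 28 and 13 | CC(C)(C)[Si](OC[C@]1(C)O[C@H]1CC/C(C)=C/CC/C(OS(=O)(=O)C(F)(F)F)=C/CO[C@@H](C(=O)OC)[C@H](CC(=O)OCC=C)C(=O)OCC[Si](C)(C)C)(c2ccccc2)c2ccccc2
F2 | step 11 | epoxy allylsilane ether of 13 | CC(C)(C)[Si](OC[C@]1(C)O[C@H]1CC/C(C)=C/CC/C(C[Si](C)(C)C)=C/CO[C@@H](C(=O)OC)[C@H](CC(=O)OCC=C)C(=O)OCC[Si](C)(C)C)(c2ccccc2)c2ccccc2
F3 | step 11 | (3S,4R,5R,9S,10S)-15-(tert-butyldiphenylsilyloxy)-3-hydroxydrim-8(12)-en-11-yl ether of 13 | CC(C)(C)[Si](OC[C@]1(C)[C@@H](O)CC[C@]2(C)[C@@H](CO[C@@H](C(=O)OC)[C@H](CC(=O)OCC=C)C(=O)OCC[Si](C)(C)C)C(=C)CC[C@@H]12)(c3ccccc3)c3ccccc3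
F4 | step 11 | (3S,4R,5R,9S,10S)-3,15-dihydroxydrim-8(12)-en-11-yl ether of 13 | OC[C@]1(C)[C@@H](O)CC[C@]2(C)[C@@H](CO[C@@H](C(=O)OC)[C@H](CC(=O)OCC=C)C(=O)OCC[Si](C)(C)C)C(=C)CC[C@@H]12
F5 | step 11 | 3,15-bis-O-(imidazol-1-ylthiocarbonyl) derivative of F4 | S=C(OC[C@]1(C)[C@@H](OC(=S)n3ccnc3)CC[C@]2(C)[C@@H](CO[C@@H](C(=O)OC)[C@H](CC(=O)OCC=C)C(=O)OCC[Si](C)(C)C)C(=C)CC[C@@H]12)n4ccnc4
F6 | step 20 | (2E,6E)-farnesyl bromide | CC(C)=CCC/C(C)=C/CC/C(C)=C/CBr
F7 | step 20 | (2E,6E)-farnesyl ether of 16 | CC(C)=CCC/C(C)=C/CC/C(C)=C/CO[C@@H](C(=O)OC)[C@H](CC(=O)OCC=C)C(=O)OC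
F8 | step 20 | (2E,6E,10E)-12-hydroxyfarnesyl ether of 16 | OC/C(C)=C/CC/C(C)=C/CC/C(C)=C/CO[C@@H](C(=O)OC)[C@H](CC(=O)OCC=C)C(=O)OC
F9 | step 20 | (2S,3S)-epoxy alcohol from F8 | OC[C@]1(C)O[C@H]1CC/C(C)=C/CC/C(C)=C/CO[C@@H](C(=O)OC)[C@H](CC(=O)OCC=C)C(=O)OC
F10 | step 20 | tert-butyldiphenylsilyl ether of F9 | CC(C)(C)[Si](OC[C@]1(C)O[C@H]1CC/C(C)=C/CC/C(C)=C/CO[C@@H](C(=O)OC)[C@H](CC(=O)OCC=C)C(=O)OC)(c2ccccc2)c2ccccc2
F11 | step 9 | (2Z,6E)-7,11-dimethyl-3-(trifluoromethylsulfonyloxy)dodeca-2,6,10-trien-1-yl 2,2,2-trichloroacetimidate | CC(C)=CCC/C(C)=C/CC/C(OS(=O)(=O)C(F)(F)F)=C/COC(=N)C(Cl)(Cl)Cl
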